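A direct plan would cut the depside ester between two finished arenes. 2-(Benzyloxy)-5-chloro-4-methoxy-3,6-dimethylbenzoic acid A1 would be activated and joined to the 4-OH of methyl 2,4-dihydroxy-3,5,6-trimethylbenzoate A2, and the benzyl ether of the coupled product A3 would be hydrogenolysed. Its weakest steps would be:
- the aroyl transfer, because a di-ortho-substituted acid would have to acylate a phenol flanked by two methyl groups while the second hydroxyl competes;
- the hydrolysis of the di-ortho-substituted methyl ester that would precede it, which would need forcing base;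
- the benzylation/hydrogenolysis pair, which would add two steps without complexity and would put the aryl chloride at risk of reduction.

Ring A is a salicylate whose C1(ester)–C2(OH)–C3(Me) half is a 3-oxopentanoate and whose C4(OMe)–C5(Cl)–C6(Me) half is an acetyl ketene acetal. The route therefore never couples two arenes. The ring B phenol captures an acylketene to give the aliphatic β-keto ester 10, and ring A is assembled last on this ester by a TiCl4-mediated formal [3+3] cyclo-aromatisation of its bis(silyloxy)diene 12 with the chloro ketene acetal 19. One operation forms C3–C4 and C1–C6 and delivers all six substituents with the 2-OH free. Hindered aroyl transfer, hydrolysis of a di-ortho-substituted ester and hydroxyl protection all disappear.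

Key step: step 9

Remark: the target has no stereocentre; the sp3 centres and double-bond geometries of the intermediates are uncontrolled and are lost on aromatisation.

Step 1
Reactants: 1 methyl 2,4-dihydroxy-3,6-dimethylbenzoate
Product: 3 methyl 5-formyl-2,4-dihydroxy-3,6-dimethylbenzoate, via α-chloro ether 2 (not isolated)
Conditions: Cl2CHOMe (1.5 equiv), TiCl4 (3 equiv), CH2Cl2, 0 °C to rt; then ice/1 M aq. HCl
Reagents that add atoms: dichloromethyl methyl ether, COC(Cl)Cl; water, O
Why: Rieche formylation (electrophilic aromatic substitution by the TiCl4-activated dichloromethyl ether) can only enter C5, the single unsubstituted ring carbon, which is ortho to the 4-OH and para to the 2-OH, and the α-chloro ether is hydrolysed to the aldehyde on work-up.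

Step 2
Reactants: 3 methyl 5-formyl-2,4-dihydroxy-3,6-dimethylbenzoate
Product: 5 methyl 2,4-dihydroxy-3,5,6-trimethylbenzoate, via benzylic alcohol 4 (not isolated)
Conditions: Et3SiH (3 equiv), CF3CO2H/CH2Cl2 1:1, 0 °C to rt
Reagents that add atoms: none
Why: Ionic hydrogenation reduces the aldehyde to the benzylic alcohol, which ionises to the hydroxyl-stabilised benzylic cation (protonated quinone methide) and takes up a second hydride to give the methyl group, while the fully substituted ring offers no position for Friedel–Crafts dimerisation.

Step 3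
Reactants: 6 2,2-dimethyl-1,3-dioxane-4,6-dione (Meldrum's acid); 7 propanoyl chloride
Product: 8 5-(1-hydroxypropylidene)-2,2-dimethyl-1,3-dioxane-4,6-dione
Conditions: pyridine (2 equiv), CH2Cl2, 0 °C to rt; 1 M aq. HCl wash
Reagents that add atoms: none
Why: C-acylation of the highly acidic Meldrum's acid by the acid chloride with pyridine gives the stable, fully enolised acyl Meldrum's acid.

Step 4
Reactants: 8 5-(1-hydroxypropylidene)-2,2-dimethyl-1,3-dioxane-4,6-dione; 5 methyl 2,4-dihydroxy-3,5,6-trimethylbenzoate
Product: 10 methyl 2-hydroxy-3,5,6-trimethyl-4-[(3-oxopentanoyl)oxy]benzoate, via propanoylketene 9 (not isolated)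
Conditions: 8 (1.15 equiv), toluene, 110 °C, 3 h
Reagents that add atoms: none
Why: Thermal retro-[4+2] fragmentation of the acyl Meldrum's acid releases acetone and CO2, and the resulting acylketene adds the phenol through an unhindered pseudopericyclic transition state that tolerates the two flanking methyl groups, the 4-OH reacting because the 2-OH is locked in a hydrogen bond to the ester carbonyl.

Step 5
Reactants: 10 methyl 2-hydroxy-3,5,6-trimethyl-4-[(3-oxopentanoyl)oxy]benzoate
Product: 12 methyl 4-{[1,3-bis(trimethylsilyloxy)penta-1,3-dien-1-yl]oxy}-3,5,6-trimethyl-2-(trimethylsilyloxy)benzoate, via mono enol ether 11 (not isolated)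
Conditions: Me3SiOTf (3.3 equiv), NEt3 (4.5 equiv), Et2O, 0 °C to rt; salt phase removed under argon, concentrated, used crude
Reagents that add atoms: trimethylsilyl trifluoromethanesulfonate, C[Si](C)(C)OS(=O)(=O)C(F)(F)F
Why: Soft enolisation with the silyl triflate and NEt3 silylates the phenol and the ketone enol (11) and then the ester carbonyl, whose oxocarbenium ion loses a γ-proton, which is the one-pot route to 1,3-bis(silyl enol ethers) of β-keto esters and exposes the aryl ester to no strong base.

Step 6
Reactants: 13 acetyl chloride; 14 1,1-dichloroethene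
Product: 16 4,4-dichlorobut-3-en-2-one, via 4,4,4-trichlorobutan-2-one 15 (not isolated)
Conditions: AlCl3 (1.05 equiv), CH2Cl2, 0 °C to rt; ice/aq. HCl; then steam distillation
Reagents that add atoms: none
Why: Friedel–Crafts-type acylation of the alkene (Darzens–Nenitzescu reaction) places the acylium ion on the CH2 terminus, chloride caps the dichloro-stabilised cation, and steam distillation eliminates HCl to the conjugated enone.

Step 7
Reactants: 16 4,4-dichlorobut-3-en-2-one
Product: 18 4,4-dimethoxybut-3-en-2-one, via 4-chloro-4-methoxybut-3-en-2-one 17 (not isolated)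
Conditions: NaOMe (2.2 equiv), MeOH, 0 °C to rt; filtration, distillation
Reagents that add atoms: sodium methoxide, [Na+].[O-]C
Why: Two successive nucleophilic vinylic substitutions (conjugate addition–elimination) by methoxide at the β-carbon of the enone replace both chlorides and stop at the push–pull ketene acetal.

Step 8
Reactants: 18 4,4-dimethoxybut-3-en-2-one
Product: 19 3-chloro-4,4-dimethoxybut-3-en-2-one
Conditions: NCS (1.05 equiv), NaHCO3 (0.5 equiv), CH2Cl2, 0 °C to rt, dark; filtration, bulb-to-bulb distillation
Reagents that add atoms: N-chlorosuccinimide, ClN1C(=O)CCC1=O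
Why: The α-carbon of the push–pull alkene is its nucleophilic site, so electrophilic α-chlorination by NCS followed by loss of the α-proton from the dialkoxycarbenium ion to the succinimide anion should give the chloro ketene acetal, the acetyl methyl group reacting far more slowly because it would first have to enolise.

Step 9
Reactants: 12 methyl 4-{[1,3-bis(trimethylsilyloxy)penta-1,3-dien-1-yl]oxy}-3,5,6-trimethyl-2-(trimethylsilyloxy)benzoate; 19 3-chloro-4,4-dimethoxybut-3-en-2-one
Product: 23 methyl 4-[(5-chloro-2-hydroxy-4-methoxy-3,6-dimethylbenzoyl)oxy]-2-hydroxy-3,5,6-trimethylbenzoate (CNP0313903.0), via open-chain enone adduct 20 (not isolated), via cyclised aldol adduct 21 (not isolated), via ring B silyl ether 22 (not isolated)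
Conditions: 19 (1.5 equiv), TiCl4 (1.5 equiv), 4 Å molecular sieves, CH2Cl2, −78 °C to 20 °C, 16 h; then 10 % aq. HCl, rt
Reagents that add atoms: none
Why: TiCl4 binds the ketone oxygen of 19 and turns the ketene acetal carbon into a dialkoxy-stabilised cationic acceptor; the terminal carbon of diene 12, its most nucleophilic site, adds there (vinylogous Mukaiyama–Michael addition) and loss of methoxide as MeOSiMe3 restores the β-methoxy enone 20, after which the remaining silyl enol ether carbon closes onto the TiCl4-activated methyl ketone (intramolecular Mukaiyama aldol, 21), and dehydration plus enolisation aromatise. The closest known reaction type is the Chan–Brownbridge formal [3+3] cyclo-aromatisation of 1,3-bis(silyl enol ethers), in its variants with 1,1-dimethoxyalk-1-en-3-ones (giving 4-methoxysalicylates) and with 2-chloro 1,3-dielectrophiles (giving 5-chlorosalicylates). Ring A is closed by a 6-(enolendo)-exo-trig aldol addition; the three sp3 centres of 21 are uncontrolled and vanish on aromatisation, so no stereocentre remains. The step needs regioselectivity, diene terminus to the acetal carbon and not to the carbonyl carbon (which would give the 6-methoxy-3,4-dimethyl isomer): the ketone carbonyl is deactivated by push–pull donation from the two methoxy groups, the Ti-bound vinylogous carbonate carbon is the cation-like site, and the diene terminus carries the largest HOMO coefficient. It also needs chemoselectivity: the aryl ester link, the hindered methyl ester and the chlorine should be inert to TiCl4 at or below 20 °C, one methoxy group is retained as the 4-OMe because the acetal carbon is at the carboxylic oxidation level, and the 2-OH emerges free from the enol silyl ether oxygen. Acidic work-up cleaves the silyl ether 22 on ring B to give 23.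

**Compound list**
1 | methyl 2,4-dihydroxy-3,6-dimethylbenzoate | COC(=O)c1c(C)cc(O)c(C)c1O | starting material
2 | methyl 5-[chloro(methoxy)methyl]-2,4-dihydroxy-3,6-dimethylbenzoate (racemic α-chloro ether) | COC(=O)c1c(C)c(C(Cl)OC)c(O)c(C)c1O | intermediate
3 | methyl 5-formyl-2,4-dihydroxy-3,6-dimethylbenzoate | COC(=O)c1c(C)c(C=O)c(O)c(C)c1O | intermediate
4 | methyl 2,4-dihydroxy-5-(hydroxymethyl)-3,6-dimethylbenzoate | COC(=O)c1c(C)c(CO)c(O)c(C)c1O | intermediate
5 | methyl 2,4-dihydroxy-3,5,6-trimethylbenzoate | COC(=O)c1c(C)c(C)c(O)c(C)c1O | intermediate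
6 | 2,2-dimethyl-1,3-dioxane-4,6-dione (Meldrum's acid) | CC1(C)OC(=O)CC(=O)O1 | starting material
7 | propanoyl chloride | CCC(=O)Cl | starting material
8 | 5-(1-hydroxypropylidene)-2,2-dimethyl-1,3-dioxane-4,6-dione | CCC(O)=C1C(=O)OC(C)(C)OC1=O | intermediate
9 | propanoylketene (3-oxopent-1-en-1-one) | CCC(=O)C=C=O | intermediate
10 | methyl 2-hydroxy-3,5,6-trimethyl-4-[(3-oxopentanoyl)oxy]benzoate | CCC(=O)CC(=O)Oc1c(C)c(C)c(C(=O)OC)c(O)c1C | intermediate
11 | methyl 3,5,6-trimethyl-2-(trimethylsilyloxy)-4-{[3-(trimethylsilyloxy)pent-2-enoyl]oxy}benzoate (E/Z mixture) | CCC(O[Si](C)(C)C)=CC(=O)Oc1c(C)c(C)c(C(=O)OC)c(O[Si](C)(C)C)c1C | intermediate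
12 | methyl 4-{[1,3-bis(trimethylsilyloxy)penta-1,3-dien-1-yl]oxy}-3,5,6-trimethyl-2-(trimethylsilyloxy)benzoate (double-bond isomer mixture) | CC=C(O[Si](C)(C)C)C=C(O[Si](C)(C)C)Oc1c(C)c(C)c(C(=O)OC)c(O[Si](C)(C)C)c1C | intermediate
13 | acetyl chloride | CC(=O)Cl | starting material
14 | 1,1-dichloroethene | C=C(Cl)Cl | starting material
15 | 4,4,4-trichlorobutan-2-one | CC(=O)CC(Cl)(Cl)Cl | intermediate
16 | 4,4-dichlorobut-3-en-2-one | CC(=O)C=C(Cl)Cl | intermediate
17 | 4-chloro-4-methoxybut-3-en-2-one (E/Z mixture) | CC(=O)C=C(Cl)OC | intermediate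
18 | 4,4-dimethoxybut-3-en-2-one | CC(=O)C=C(OC)OC | intermediate
19 | 3-chloro-4,4-dimethoxybut-3-en-2-one | CC(=O)C(Cl)=C(OC)OC | intermediate
20 | methyl 4-{[6-chloro-5-methoxy-4-methyl-7-oxo-3-(trimethylsilyloxy)octa-2,5-dienoyl]oxy}-3,5,6-trimethyl-2-(trimethylsilyloxy)benzoate (racemic, double-bond isomer mixture) | CC(=O)C(Cl)=C(OC)C(C)C(O[Si](C)(C)C)=CC(=O)Oc1c(C)c(C)c(C(=O)OC)c(O[Si](C)(C)C)c1C | intermediate
21 | methyl 4-{[(3-chloro-2-hydroxy-4-methoxy-2,5-dimethyl-6-oxocyclohex-3-en-1-yl)carbonyl]oxy}-3,5,6-trimethyl-2-(trimethylsilyloxy)benzoate (diastereomer mixture; titanium alkoxide in the flask) | CC1(O)C(Cl)=C(OC)C(C)C(=O)C1C(=O)Oc1c(C)c(C)c(C(=O)OC)c(O[Si](C)(C)C)c1C | intermediate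
22 | methyl 4-[(5-chloro-2-hydroxy-4-methoxy-3,6-dimethylbenzoyl)oxy]-3,5,6-trimethyl-2-(trimethylsilyloxy)benzoate | COC(=O)c1c(C)c(C)c(OC(=O)c2c(C)c(Cl)c(OC)c(C)c2O)c(C)c1O[Si](C)(C)C | intermediate
23 | methyl 4-[(5-chloro-2-hydroxy-4-methoxy-3,6-dimethylbenzoyl)oxy]-2-hydroxy-3,5,6-trimethylbenzoate (CNP0313903.0) | COC(=O)c1c(C)c(C)c(OC(=O)c2c(C)c(Cl)c(OC)c(C)c2O)c(C)c1O | target

Total steps: 9. Longest linear sequence: 5 (steps 1, 2, 4, 5, 9).

Steps most likely to fail:

1. Step 9. The conjugate addition may stall at the fully substituted, chlorine-bearing acetal carbon, TiCl4 may dealkylate the chloro ketene acetal before it reacts, or the first C–C bond may form at the carbonyl carbon and lead to the regioisomeric arene. The fallback sets out from 12 and 18 and comes back at 23. Diene 12 would be condensed under the same TiCl4 protocol with the chlorine-free, less hindered ketene acetal 18 to give methyl 2-hydroxy-4-[(2-hydroxy-4-methoxy-3,6-dimethylbenzoyl)oxy]-3,5,6-trimethylbenzoate F1. Its single aromatic C–H (C5 of ring A, para to the hydroxyl and ortho to the methoxy group) would then be chlorinated with SO2Cl2 (1.05 equiv, CH2Cl2, 0 °C) to give 23. Ring B is fully substituted and deactivated by its ester and acyloxy groups, so the chlorine would be placed by aromatic substitution instead of by the ring construction.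

2. Step 8. Chloride- or acid-induced dealkylation and hydrolysis of the ketene acetal to the β-keto ester, or further chlorination at the acetyl methyl group, may consume the material. The fallback sets out from 13 and comes back at 19. Acetyl chloride 13 would acylate trichloroethene (AlCl3, CH2Cl2) to give 3,4,4,4-tetrachlorobutan-2-one F2, which would lose HCl on distillation to 3,4,4-trichlorobut-3-en-2-one F3. NaOMe (2.1 equiv, MeOH, 0 °C) would then replace only the two β-chlorines by addition–elimination to give 19. The chlorine at C3 would thus arrive with the alkene building block, and no electrophilic halogenation of an acid-sensitive ketene acetal would be needed.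

3. Step 5. Silylation of the ester carbonyl may remain incomplete, C-silylation may compete, or the diene may hydrolyse during isolation. The fallback sets out from 10 and comes back at 12. Instead of the one-pot soft enolisation, 10 would be converted with Me3SiCl/NEt3 (THF, rt) into the isolable mono enol ether 11. Compound 11 would then be deprotonated irreversibly at the γ-position with LiN(iPr)2 (1.1 equiv, THF, −78 °C) and O-silylated with Me3SiCl to give 12. Enolates of 2,6-disubstituted aryl esters are persistent at this temperature, and the γ-proton is more acidic than the benzylic protons of ring B.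

**Further compounds**
F1 | step 9 | methyl 2-hydroxy-4-[(2-hydroxy-4-methoxy-3,6-dimethylbenzoyl)oxy]-3,5,6-trimethylbenzoate | COC(=O)c1c(C)c(C)c(OC(=O)c2c(C)cc(OC)c(C)c2O)c(C)c1O
F2 | step 8 | 3,4,4,4-tetrachlorobutan-2-one (racemic) | CC(=O)C(Cl)C(Cl)(Cl)Cl
F3 | step 8 | 3,4,4-trichlorobut-3-en-2-one | CC(=O)C(Cl)=C(Cl)Cl
F0 | step 5 | none | none
A1 | direct plan | 2-(benzyloxy)-5-chloro-4-methoxy-3,6-dimethylbenzoic acid | OC(=O)c1c(C)c(Cl)c(OC)c(C)c1OCc1ccccc1
A2 | direct plan | methyl 2,4-dihydroxy-3,5,6-trimethylbenzoate | COC(=O)c1c(C)c(C)c(O)c(C)c1O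
A3 | direct plan | methyl 4-{[2-(benzyloxy)-5-chloro-4-methoxy-3,6-dimethylbenzoyl]oxy}-2-hydroxy-3,5,6-trimethylbenzoate | COC(=O)c1c(C)c(C)c(OC(=O)c2c(C)c(Cl)c(OC)c(C)c2OCc2ccccc2)c(C)c1O
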